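Count the exposure.

| flask | starting complex | incoming ligand | remark | time |
|---|---|---|---|---|
| ochre | 0.20 M | 0.24 M | run made earlier |  |
| teal | 0.10 M | 0.24 M | run made earlier |  |
| alpha | 0.20 M | 0.240 M | one stirred flow tank at steady state, fed with the mixture as stated, mean residence time 50 min |  |
| gamma | 0.20 M | 0.240 M (fed, over 40.0 min) | a stirred flask in which incoming ligand is dosed at a steady rate over 40.0 min without added volume, worked up at 50 min | 50 min |
| epsilon | 0.20 M | 0.240 M | everything together in a closed stirred flask, run for 50 min | 50 min |
| theta | 0.20 M (fed, over 40.0 min) | 0.240 M | a stirred flask in which starting complex is dosed at a steady rate over 40.0 min without added volume, worked up at 50 min | 50 min |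

| run | time / min | complex with three exchanged / % | side product / % |
|---|---|---|---|
| ochre | 2.50 | 0.9 | 0 |
| ochre | 6.00 | 2.6 | 0.2 |
| ochre | 12.0 | 4.2 | 0.8 |
| ochre | 30.0 | 5.4 | 1.7 |
| teal | 2.50 | 0.7 | 0 |
| teal | 5.00 | 2.9 | 0 |
| teal | 8.00 | 7.3 | 0 |
| teal | 10.0 | 9.3 | 0.2 |

(readings scatter by 0.3 percentage points)

- percent here means starting complex units held: one side product counts as two
- the stated concentrations are those of everything mixed, before any reaction; amounts are the same in each set-up
- steps thought possible: complex with two exchanged + incoming ligand -> leaving ligand + complex with three exchanged; complex with one exchanged + incoming ligand -> leaving ligand + complex with two exchanged; starting complex + incoming ligand -> leaving ligand + complex with one exchanged; 2 incoming ligand -> homo dimer; starting complex + complex with three exchanged -> side product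
- the feed brings no volume worth counting
- the earlier runs were made in a closed, stirred flask

- the set-up with the highest share of complex with three exchanged in all that became complex with three exchanged or side product, at the outlet or at the end ("none" if the first two lie within 2 percentage points) (alpha / gamma / epsilon / theta / none)
- share of complex with three exchanged in all that became complex with three exchanged or side product, at the outlet or at the end, alpha
- share of complex with three exchanged in all that became complex with three exchanged or side product, at the outlet or at the end, gamma
- share of complex with three exchanged in all that became complex with three exchanged or side product, at the outlet or at the end, epsilon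
- share of complex with three exchanged in all that became complex with three exchanged or side product, at the outlet or at the end, theta

The listed step that eats product is starting complex + complex with three exchanged -> side product. Each turn removes one complex with three exchanged and adds two counted units of side product, all as fractions of the charge. Side product therefore equals twice a loss rate times the area under the curve of complex with three exchanged. In ochre that area is 1.14 min of charge, so the reading 1.7% gives a loss rate of 0.00745 min⁻¹.

At 30.0 min the readings of ochre put side product over twice complex with three exchanged at 0.157. Epsilon is ochre continued. Taking product formation as ended, a first round with the product held constant gives 0.306. Putting its decay back gives 0.343, the exposure number: side product over twice complex with three exchanged, or roughly loss rate times holding time. The share (selectivity) is one over one plus twice that number, so epsilon gets 59.3%.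

With the same rate, alpha holds product for 50 min and gets 57.3%. Gamma's product, taken as born on average 26.7 min into the feed, gets an estimated 74.2%. Theta's, taken as born evenly over its feed, gets an estimated 69.1%.

The loss rate was read at ochre's charge of starting complex. Teal, with half of that charge, tests it: with the rate halved, the reckoning gives 0.278% of side product against the reading 0.2%, with scatter 0.3 percentage points.

The forecast names gamma: alpha 53%, gamma 74%, epsilon 66%, theta 60%. Of gamma it says “little dimer forms and product appears late, so exposure is short”. On epsilon its 66% stands above this reckoning's 59.3%.

    complex with two exchanged + incoming ligand → leaving ligand + complex with three exchanged (k = 0.00480 M⁻¹ s⁻¹)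
    complex with one exchanged + incoming ligand → leaving ligand + complex with two exchanged (k = 0.0550 M⁻¹ s⁻¹)
    starting complex + incoming ligand → leaving ligand + complex with one exchanged (k = 0.0120 M⁻¹ s⁻¹)
    2 incoming ligand → homo dimer (k = 0.00130 M⁻¹ s⁻¹)
    starting complex + complex with three exchanged → side product (k = 0.00150 M⁻¹ s⁻¹)

The flasks give gamma first with 76.5%, then theta 64.4%, epsilon 56.7% and alpha 54.1%. Epsilon's share means an exposure number of 0.381 against the reckoned 0.343. A neighbouring flask has epsilon's recipe with 0.096 M of incoming ligand, and 70.0% of starting complex stands at its end against epsilon's 41.1%. Scaling the number by that ratio, with the holding time kept, gives 0.650 and a share of 43.5%. That neighbouring flask gives 41.8%.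

The runs were generated by integration for an exercise.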